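The readings are calculated on assumed constants; noise was put on by code.

Read the first point of each run before anything else: I treat the further reaction of target there as a small correction and count each percent of target as a percent of substrate gone.

| flask | substrate | gas phase | remark | time |
|---|---|---|---|---|
| cedar | 0.20 M | 41 mM (held) | run made earlier |  |
| alder | 0.30 M | 41 mM (held) | run made earlier |  |
| flask | 0.40 M | 41 mM (held) |  | 10 h |

| run | time / h | target / % |
|---|---|---|
| cedar | 1.50 | 17.1 |
| cedar | 3.00 | 30.6 |
| cedar | 5.00 | 41.5 |
| cedar | 6.00 | 44.9 |
| cedar | 8.00 | 46.5 |
| cedar | 10.0 | 47.4 |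
| alder | 0.667 | 8.4 |
| alder | 2.00 | 22.4 |
| alder | 4.00 | 34.3 |
| alder | 5.00 | 41.2 |
| alder | 8.00 | 47.0 |
| alder | 10.0 | 47.7 |

(readings scatter by 0.5 percentage points)

- the target standing at 10 h, as a percentage of the substrate charged
- concentration of dissolved gas in solution at 10 h, in percent of saturation

- the numbers in the tables scatter with a standard deviation of 0.5 percentage points
- at the start none of the gas phase is in solution

**First instants.** Dissolved gas starts from nothing, but the first readings already show target. From them I reckon, averaging cedar and alder:

k′ = mean of −ln(fraction not yet target)/t = 0.128 h⁻¹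

This k′ is the pseudo-first-order constant, the fractional loss of [substrate] per hour.

**Middle.** At 5.00 h, cedar shows 41.5% and alder 41.2%. They differ by 0.3 percentage points, and a reading scatters by 0.5 points, so I lay the flask on the same percent curve.

**End.** For the flask at 10 h:

substrate left = exp(−k′t) = 27.7%

Between 8.00 h and 10.0 h, the same reckoning takes 8.1 points of the charge from substrate, yet cedar's target rises from 46.5% to 47.4%, less than that. So I read cedar's target as consumed while it forms, a consecutive reaction near its maximum. For the flask I take the mean of the cedar and alder readings at 10.0 h, 47.6%, which in my reckoning leaves 24.7% of the charge in neither substrate nor target.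

The forecast gives 46.9% of target (45.3% to 48%) and dissolved gas at 97% of saturation (92% to 99.5%), and for the flask at 10 h it says “about 2.3% of the substrate remains”. We nearly agree on target but part on substrate, where I reckon 27.7%.

The flask gives 47.3% of target, with dissolved gas at 92.8% of saturation.

    gas phase ⇌ dissolved gas, rate k1*(csat - [dissolved gas]) (kL = 11.6 h⁻¹)
    substrate + dissolved gas → target (k = 3.77 M⁻¹ h⁻¹)
    dissolved gas + target → over-reacted product (k = 2.16 M⁻¹ h⁻¹)
    2 dissolved gas → self-condensation product (k = 1.46 M⁻¹ h⁻¹)

Target moves by 5 points when the reading goes to 5.67 h or 14.5 h, all amounts held. Put to use again, exp(−k′t) gives 27.7% of substrate for the flask at 10 h, where it holds 25%. For the same flask read at 2.5 h, it gives 72.6%, and that flask holds 71.8%.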